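The side chain (C1'–C8', counted from the ether oxygen on coumarin C4) is cut at C4'–C5'. Its C2'=C3' trisubstituted alkene lies γ,δ to the oxygenated C6', the retron of a Claisen rearrangement. One acid-catalysed ketal-type Claisen reaction between a coumarin-bearing secondary allylic alcohol (C2' carbinol, C3'=C4' methylene) and 2-methoxy-3-methylbuta-1,3-diene therefore forms C4'–C5', shifts the alkene to C2'=C3' with the required geometry and delivers the isoprenoid terminus as an isopropenyl ketone. The 5-methylcoumarin ring system is carried through untouched. CBS reduction and invertive substitution by a protected hydroperoxide then set the (S)-hydroperoxide at C6'.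

Key step: step 8

Assumption (chemistry): compounds 1, 2, 5, 9, 13 and 21 and all reagents are taken as catalogue chemicals; the carbinol centre of 12 is made racemic on purpose because step 8 erases it.

Step 1
Reactants: 1 1-(2-hydroxy-6-methylphenyl)ethan-1-one; 2 diethyl carbonate
Product: 4 4-hydroxy-5-methyl-2H-chromen-2-one, via β-keto ester 3 (not isolated)
Conditions: NaH (4 equiv), toluene, 110 °C; then 2 M HCl
Reagents that add atoms: none
Why: Claisen-type C-acylation of the methyl ketone enolate by the carbonate followed by lactonisation onto the phenoxide (the standard 4-hydroxycoumarin synthesis from 2-hydroxyacetophenones) should place the 6'-methyl group at coumarin C5.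

Step 2
Reactants: 4 4-hydroxy-5-methyl-2H-chromen-2-one; 5 allyl bromide
Product: 6 5-methyl-4-(prop-2-en-1-yloxy)-2H-chromen-2-one
Conditions: K2CO3, acetone, reflux
Reagents that add atoms: none
Why: Williamson O-alkylation of the acidic vinylogous acid with a reactive allylic halide should give mainly the 4-O-allyl ether, and 56 °C is too low for its Claisen shift to C3.

Step 3
Reactants: 6 5-methyl-4-(prop-2-en-1-yloxy)-2H-chromen-2-one
Product: 8 2-[(5-methyl-2-oxo-2H-chromen-4-yl)oxy]acetaldehyde, via vicinal diol 7 (not isolated)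
Conditions: OsO4 (2 mol%), NaIO4 (4 equiv), 2,6-lutidine, dioxane/H2O (3:1), rt
Reagents that add atoms: osmium tetroxide, O=[Os](=O)(=O)=O; sodium periodate, [Na+].[O-]I(=O)(=O)=O
Why: Lemieux–Johnson oxidation (catalytic dihydroxylation, periodate cleavage) should attack the isolated terminal vinyl group much faster than the conjugated pyrone C3=C4 bond.

Step 4
Reactants: 9 2-bromoprop-2-en-1-ol
Product: 10 [(2-bromoprop-2-en-1-yl)oxy](tert-butyl)dimethylsilane
Conditions: TBSCl, imidazole, CH2Cl2, 0 °C to rt
Reagents that add atoms: tert-butyldimethylsilyl chloride, CC(C)(C)[Si](C)(C)Cl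
Why: Standard silylation of a primary alcohol; the silyl ether blocks this hydroxyl from entering the ketal exchange of step 8.

Step 5
Reactants: 8 2-[(5-methyl-2-oxo-2H-chromen-4-yl)oxy]acetaldehyde; 10 [(2-bromoprop-2-en-1-yl)oxy](tert-butyl)dimethylsilane
Product: 12 rac-4-{[3-({[tert-butyl(dimethyl)silyl]oxy}methyl)-2-hydroxybut-3-en-1-yl]oxy}-5-methyl-2H-chromen-2-one, via alkenylchromium(III) dichloride 11 (not isolated)
Conditions: CrCl2 (4 equiv), NiCl2 (2 mol%), DMF, rt
Reagents that add atoms: none
Why: Nozaki–Hiyama–Kishi coupling: the alkenylchromium(III) species adds to the aldehyde and leaves the lactone alone; the new carbinol centre is formed racemic, which is sufficient.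

Step 6
Reactants: 13 3-methylbut-3-en-2-one
Product: 14 1,3,3-trimethoxy-2-methylbutane
Conditions: HC(OMe)3, MeOH, TsOH·H2O (cat.), 0 °C to rt; NaOMe quench, distillation
Reagents that add atoms: trimethyl orthoformate, COC(OC)OC; methanol, CO
Why: Acid-catalysed conjugate addition of methanol and ketalisation by the orthoformate, as in the conversion of methyl vinyl ketone into 1,3,3-trimethoxybutane.

Step 7
Reactants: 14 1,3,3-trimethoxy-2-methylbutane
Product: 15 2-methoxy-3-methylbuta-1,3-diene
Conditions: KHSO4 (cat.), hydroquinone (trace), 150 °C, product distilled out; redistilled from K2CO3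
Reagents that add atoms: none
Why: Acid-catalysed thermal loss of two molecules of methanol (ketal to enol ether, then elimination of the β-methoxy group) should converge on the conjugated 2-alkoxydiene, which is removed by distillation.

Step 8
Reactants: 12 rac-4-{[3-({[tert-butyl(dimethyl)silyl]oxy}methyl)-2-hydroxybut-3-en-1-yl]oxy}-5-methyl-2H-chromen-2-one; 15 2-methoxy-3-methylbuta-1,3-diene
Product: 18 4-{[(2Z)-3-({[tert-butyl(dimethyl)silyl]oxy}methyl)-7-methyl-6-oxoocta-2,7-dien-1-yl]oxy}-5-methyl-2H-chromen-2-one, via mixed methyl ketal 16 (not isolated), via allyl dienyl ether 17 (not isolated)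
Conditions: 15 (5 equiv), 2,4-dinitrophenol (0.1 equiv), hydroquinone (trace), toluene, 105 °C, sealed tube
Reagents that add atoms: none
Why: Acid-catalysed addition of the secondary hydroxyl of 12 to the enol ether of 15 gives mixed ketal 16, which loses methanol to allyl dienyl ether 17; a concerted suprafacial [3,3]-sigmatropic (Claisen) shift through a chair transition state then forms the C4'–C5' σ-bond, breaks C2'–O, moves the alkene to C2'=C3' and unveils the C6' carbonyl of an isopropenyl ketone. The closest known reaction type is the ketal/2-alkoxydiene Claisen rearrangement of 2-substituted secondary allylic alcohols, the enone-forming relative of the Saucy–Marbet and Johnson–Claisen reactions used to build trisubstituted isoprenoid alkenes. No ring is closed and no stereocentre is created: the racemic carbinol centre of 12 is erased and both carbons of the new bond are CH2. The alkene geometry is set by the chair, in which the coumarinyloxymethyl group on C2' sits pseudo-equatorial to avoid a 1,3-diaxial contact with the isopropenyl group on the enol-ether carbon, so that C1' ends up trans to C4' and cis to the CH2OTBS group, as the target requires. The step needs reaction at the secondary allylic hydroxyl only and survival of the newly formed 4-allyloxycoumarin unit; the first is secured by the silyl ether on the primary hydroxyl, the second by holding the bath near 105 °C, below the range in which 4-allyloxycoumarins shift their allyl group to C3.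

Step 9
Reactants: 18 4-{[(2Z)-3-({[tert-butyl(dimethyl)silyl]oxy}methyl)-7-methyl-6-oxoocta-2,7-dien-1-yl]oxy}-5-methyl-2H-chromen-2-one
Product: 19 4-{[(2Z,6R)-3-({[tert-butyl(dimethyl)silyl]oxy}methyl)-6-hydroxy-7-methylocta-2,7-dien-1-yl]oxy}-5-methyl-2H-chromen-2-one
Conditions: (S)-Me-CBS oxazaborolidine (0.2 equiv), catecholborane (1.8 equiv), toluene, −78 °C; MeOH quench, pH 7 buffer
Reagents that add atoms: none
Why: Corey–Bakshi–Shibata reduction with the isopropenyl group acting as the large substituent should deliver hydride under catalyst control to give the (R)-carbinol, while catecholborane at −78 °C spares the lactone and the alkenes and disfavours 1,4-reduction.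

Step 10
Reactants: 19 4-{[(2Z,6R)-3-({[tert-butyl(dimethyl)silyl]oxy}methyl)-6-hydroxy-7-methylocta-2,7-dien-1-yl]oxy}-5-methyl-2H-chromen-2-one
Product: 20 (2Z,6R)-3-({[tert-butyl(dimethyl)silyl]oxy}methyl)-7-methyl-1-[(5-methyl-2-oxo-2H-chromen-4-yl)oxy]octa-2,7-dien-6-yl methanesulfonate
Conditions: MsCl, Et3N, CH2Cl2, −30 °C; cold aqueous work-up, used at once without chromatography
Reagents that add atoms: methanesulfonyl chloride, CS(=O)(=O)Cl
Why: O-sulfonylation forms only the O–S bond, so the C6' configuration is retained while the hydroxyl becomes a leaving group.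

Step 11
Reactants: 21 2,3-dimethylbut-2-ene
Product: 23 2-hydroperoxy-2-methoxypropane, via primary ozonide 22 (not isolated)
Conditions: O3, MeOH/CH2Cl2, −78 °C; no reductive work-up, volatiles removed cold under reduced pressure
Reagents that add atoms: ozone, [O-][O+]=O; methanol, CO
Why: Ozonolysis in methanol: the primary ozonide fragments to acetone and acetone O-oxide (Criegee intermediate), which methanol captures as the α-methoxy hydroperoxide, a hydroperoxide carrying its own acid-labile ketal protection.

Step 12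
Reactants: 20 (2Z,6R)-3-({[tert-butyl(dimethyl)silyl]oxy}methyl)-7-methyl-1-[(5-methyl-2-oxo-2H-chromen-4-yl)oxy]octa-2,7-dien-6-yl methanesulfonate; 23 2-hydroperoxy-2-methoxypropane
Product: 24 4-{[(2Z,6S)-3-({[tert-butyl(dimethyl)silyl]oxy}methyl)-6-[(2-methoxypropan-2-yl)peroxy]-7-methylocta-2,7-dien-1-yl]oxy}-5-methyl-2H-chromen-2-one
Conditions: 23 (2 equiv), CsOH·H2O (1.5 equiv), DMF, 0 °C
Reagents that add atoms: none
Why: SN2 alkylation of the caesium peroxide anion (an α-effect nucleophile) by the secondary mesylate should proceed with inversion at C6', turning the (R)-sulfonate into the (S)-peroxyketal; the hydroperoxide is kept in excess over the base so that no free hydroxide meets the lactone.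

Step 13
Reactants: 24 4-{[(2Z,6S)-3-({[tert-butyl(dimethyl)silyl]oxy}methyl)-6-[(2-methoxypropan-2-yl)peroxy]-7-methylocta-2,7-dien-1-yl]oxy}-5-methyl-2H-chromen-2-one
Product: 25 4-{[(2Z,6S)-6-hydroperoxy-3-(hydroxymethyl)-7-methylocta-2,7-dien-1-yl]oxy}-5-methyl-2H-chromen-2-one
Conditions: AcOH/THF/H2O (3:1:1), rt
Reagents that add atoms: none
Why: Mild aqueous acid should hydrolyse the peroxyketal quickly and the primary silyl ether more slowly, without touching the O–O bond, the C6' centre, the allylic ether or the lactone.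

Compound list
1 | 1-(2-hydroxy-6-methylphenyl)ethan-1-one | CC(=O)c1c(C)cccc1O | starting material
2 | diethyl carbonate | CCOC(=O)OCC | starting material
3 | ethyl 3-(2-hydroxy-6-methylphenyl)-3-oxopropanoate (sodium salt in the flask) | CCOC(=O)CC(=O)c1c(C)cccc1O | intermediate (not isolated)
4 | 4-hydroxy-5-methyl-2H-chromen-2-one | Cc1cccc2oc(=O)cc(O)c12 | intermediate
5 | allyl bromide | C=CCBr | starting material
6 | 5-methyl-4-(prop-2-en-1-yloxy)-2H-chromen-2-one | C=CCOc1cc(=O)oc2cccc(C)c12 | intermediate
7 | rac-4-(2,3-dihydroxypropoxy)-5-methyl-2H-chromen-2-one | OCC(O)COc1cc(=O)oc2cccc(C)c12 | intermediate (not isolated)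
8 | 2-[(5-methyl-2-oxo-2H-chromen-4-yl)oxy]acetaldehyde | O=CCOc1cc(=O)oc2cccc(C)c12 | intermediate
9 | 2-bromoprop-2-en-1-ol | C=C(Br)CO | starting material
10 | [(2-bromoprop-2-en-1-yl)oxy](tert-butyl)dimethylsilane | C=C(Br)CO[Si](C)(C)C(C)(C)C | intermediate
11 | dichloro[3-{[tert-butyl(dimethyl)silyl]oxy}prop-1-en-2-yl]chromium(III) | C=C(CO[Si](C)(C)C(C)(C)C)[Cr](Cl)Cl | intermediate (not isolated)
12 | rac-4-{[3-({[tert-butyl(dimethyl)silyl]oxy}methyl)-2-hydroxybut-3-en-1-yl]oxy}-5-methyl-2H-chromen-2-one | C=C(CO[Si](C)(C)C(C)(C)C)C(O)COc1cc(=O)oc2cccc(C)c12 | intermediate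
13 | 3-methylbut-3-en-2-one | CC(=O)C(C)=C | starting material
14 | rac-1,3,3-trimethoxy-2-methylbutane | COCC(C)C(C)(OC)OC | intermediate
15 | 2-methoxy-3-methylbuta-1,3-diene | C=C(C)C(=C)OC | intermediate
16 | mixed methyl ketal: 4-{[3-({[tert-butyl(dimethyl)silyl]oxy}methyl)-2-[(2-methoxy-3-methylbut-3-en-2-yl)oxy]but-3-en-1-yl]oxy}-5-methyl-2H-chromen-2-one (diastereomer mixture) | C=C(C)C(C)(OC)OC(COc1cc(=O)oc2cccc(C)c12)C(=C)CO[Si](C)(C)C(C)(C)C | intermediate (not isolated)
17 | allyl dienyl ether: rac-4-{[3-({[tert-butyl(dimethyl)silyl]oxy}methyl)-2-[(3-methylbuta-1,3-dien-2-yl)oxy]but-3-en-1-yl]oxy}-5-methyl-2H-chromen-2-one | C=C(C)C(=C)OC(COc1cc(=O)oc2cccc(C)c12)C(=C)CO[Si](C)(C)C(C)(C)C | intermediate (not isolated)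
18 | 4-{[(2Z)-3-({[tert-butyl(dimethyl)silyl]oxy}methyl)-7-methyl-6-oxoocta-2,7-dien-1-yl]oxy}-5-methyl-2H-chromen-2-one | C=C(C)C(=O)CC/C(=C/COc1cc(=O)oc2cccc(C)c12)CO[Si](C)(C)C(C)(C)C | intermediate
19 | 4-{[(2Z,6R)-3-({[tert-butyl(dimethyl)silyl]oxy}methyl)-6-hydroxy-7-methylocta-2,7-dien-1-yl]oxy}-5-methyl-2H-chromen-2-one | C=C(C)[C@@H](CC/C(=C/COc1cc(=O)oc2cccc(C)c12)CO[Si](C)(C)C(C)(C)C)O | intermediate
20 | (2Z,6R)-3-({[tert-butyl(dimethyl)silyl]oxy}methyl)-7-methyl-1-[(5-methyl-2-oxo-2H-chromen-4-yl)oxy]octa-2,7-dien-6-yl methanesulfonate | C=C(C)[C@@H](CC/C(=C/COc1cc(=O)oc2cccc(C)c12)CO[Si](C)(C)C(C)(C)C)OS(C)(=O)=O | intermediate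
21 | 2,3-dimethylbut-2-ene | CC(C)=C(C)C | starting material
22 | 4,4,5,5-tetramethyl-1,2,3-trioxolane (primary ozonide) | CC1(C)OOOC1(C)C | intermediate (not isolated)
23 | 2-hydroperoxy-2-methoxypropane | COC(C)(C)OO | intermediate
24 | 4-{[(2Z,6S)-3-({[tert-butyl(dimethyl)silyl]oxy}methyl)-6-[(2-methoxypropan-2-yl)peroxy]-7-methylocta-2,7-dien-1-yl]oxy}-5-methyl-2H-chromen-2-one | C=C(C)[C@H](CC/C(=C/COc1cc(=O)oc2cccc(C)c12)CO[Si](C)(C)C(C)(C)C)OOC(C)(C)OC | intermediate
25 | 4-{[(2Z,6S)-6-hydroperoxy-3-(hydroxymethyl)-7-methylocta-2,7-dien-1-yl]oxy}-5-methyl-2H-chromen-2-one | C=C(C)[C@H](CC/C(=C/COc1cc(=O)oc2cccc(C)c12)CO)OO | target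

Total step count: 13
Longest linear sequence: 9 steps (1, 2, 3, 5, 8, 9, 10, 12, 13)

Steps most likely to fail

Step 12. The peroxide anion may attack the terminal methylene in an SN2' sense, the allylic mesylate may ionise so that the configuration at C6' erodes, or the anion may add to the coumarin at C2 or C4. The fallback moves the substitution to a non-allylic carbon by masking the isopropenyl alkene; it sets out from enone 18 and comes back at peroxyketal 24. Conjugate addition of benzeneselenol (PhSeSePh, NaBH4, EtOH, then AcOH, 0 °C) to 18 should give the β-(phenylselanyl) ketone F1 as a mixture at C7'. CBS reduction as in step 9 should give the (6R)-alcohol F2, and MsCl/Et3N the mesylate F3. Substitution with 23 and CsOH·H2O in DMF at 0 °C should then give the (6S)-peroxyketal selenide F4 with inversion, now without any allylic pathway. Oxidation at selenium (NaIO4, NaHCO3, aqueous THF, 0 °C to rt) should give the selenoxide F5, which is not isolated; its syn-elimination can only use the C7' hydrogen and restores the isopropenyl group, giving 24.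

Step 8. At the temperature of the rearrangement the product's 4-allyloxycoumarin may undergo a second [3,3] shift to coumarin C3, the coumarinyl group of 12 may migrate to the neighbouring secondary oxygen under acid, or the chair preference may be weaker than expected and lower the alkene selectivity. The fallback runs the same rearrangement without the coumarin and attaches it afterwards; it sets out from vinyl bromide 10 and comes back at enone 18. Nozaki–Hiyama–Kishi coupling of 10 (through 11) with commercial (4-methoxybenzyloxy)acetaldehyde should give the PMB-protected allylic alcohol F6. Under the conditions of step 8 this should pass through the mixed methyl ketal F7 and the allyl dienyl ether F8, neither isolated, to the PMB-protected enone F9. DDQ (CH2Cl2/pH 7 buffer, 0 °C) should release the primary allylic alcohol F10, and Mitsunobu etherification with 4 (PPh3, DIAD, THF, 0 °C) should give 18.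

Step 9. Facial discrimination between the isopropenyl group and the primary alkyl chain may be insufficient, or 1,4-reduction of the enone may compete. The fallback replaces catalyst-controlled reduction by kinetic resolution; it sets out from enone 18 and comes back at alcohol 19. Luche reduction (NaBH4, CeCl3·7H2O, MeOH, −40 °C) should give the racemic allylic alcohol F11. Sharpless kinetic resolution (Ti(OiPr)4, L-(+)-diisopropyl tartrate, t-BuOOH 0.6 equiv, 4 Å sieves, CH2Cl2, −20 °C) should epoxidise the (S)-enantiomer to the erythro epoxy alcohol F12 and leave (R)-alcohol 19, which is separated by chromatography; the other alkene carries no free allylic hydroxyl and should not react.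

Further compounds
F1 | step 12 | 4-{[(2Z)-3-({[tert-butyl(dimethyl)silyl]oxy}methyl)-7-methyl-6-oxo-8-(phenylselanyl)oct-2-en-1-yl]oxy}-5-methyl-2H-chromen-2-one (mixture at C7') | CC(C[Se]c1ccccc1)C(=O)CC/C(=C/COc1cc(=O)oc2cccc(C)c12)CO[Si](C)(C)C(C)(C)C
F2 | step 12 | 4-{[(2Z,6R)-3-({[tert-butyl(dimethyl)silyl]oxy}methyl)-6-hydroxy-7-methyl-8-(phenylselanyl)oct-2-en-1-yl]oxy}-5-methyl-2H-chromen-2-one (mixture at C7') | CC(C[Se]c1ccccc1)[C@@H](CC/C(=C/COc1cc(=O)oc2cccc(C)c12)CO[Si](C)(C)C(C)(C)C)O
F3 | step 12 | (2Z,6R)-3-({[tert-butyl(dimethyl)silyl]oxy}methyl)-7-methyl-1-[(5-methyl-2-oxo-2H-chromen-4-yl)oxy]-8-(phenylselanyl)oct-2-en-6-yl methanesulfonate (mixture at C7') | CC(C[Se]c1ccccc1)[C@@H](CC/C(=C/COc1cc(=O)oc2cccc(C)c12)CO[Si](C)(C)C(C)(C)C)OS(C)(=O)=O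
F4 | step 12 | 4-{[(2Z,6S)-3-({[tert-butyl(dimethyl)silyl]oxy}methyl)-6-[(2-methoxypropan-2-yl)peroxy]-7-methyl-8-(phenylselanyl)oct-2-en-1-yl]oxy}-5-methyl-2H-chromen-2-one (mixture at C7') | CC(C[Se]c1ccccc1)[C@H](CC/C(=C/COc1cc(=O)oc2cccc(C)c12)CO[Si](C)(C)C(C)(C)C)OOC(C)(C)OC
F5 | step 12 | selenoxide of F4 (not isolated; mixture at C7' and Se) | CC(C[Se](=O)c1ccccc1)[C@H](CC/C(=C/COc1cc(=O)oc2cccc(C)c12)CO[Si](C)(C)C(C)(C)C)OOC(C)(C)OC
F6 | step 8 | rac-3-({[tert-butyl(dimethyl)silyl]oxy}methyl)-1-[(4-methoxyphenyl)methoxy]but-3-en-2-ol | C=C(CO[Si](C)(C)C(C)(C)C)C(O)COCc1ccc(OC)cc1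
F7 | step 8 | mixed methyl ketal of F6 with 15 (not isolated; diastereomer mixture) | C=C(C)C(C)(OC)OC(COCc1ccc(OC)cc1)C(=C)CO[Si](C)(C)C(C)(C)C
F8 | step 8 | allyl dienyl ether from F7 (not isolated; racemic) | C=C(C)C(=C)OC(COCc1ccc(OC)cc1)C(=C)CO[Si](C)(C)C(C)(C)C
F9 | step 8 | (6Z)-6-({[tert-butyl(dimethyl)silyl]oxy}methyl)-8-[(4-methoxyphenyl)methoxy]-2-methylocta-1,6-dien-3-one | C=C(C)C(=O)CC/C(=C/COCc1ccc(OC)cc1)CO[Si](C)(C)C(C)(C)C
F10 | step 8 | (6Z)-6-({[tert-butyl(dimethyl)silyl]oxy}methyl)-8-hydroxy-2-methylocta-1,6-dien-3-one | C=C(C)C(=O)CC/C(=C/CO)CO[Si](C)(C)C(C)(C)C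
F11 | step 9 | rac-4-{[(2Z)-3-({[tert-butyl(dimethyl)silyl]oxy}methyl)-6-hydroxy-7-methylocta-2,7-dien-1-yl]oxy}-5-methyl-2H-chromen-2-one | C=C(C)C(O)CC/C(=C/COc1cc(=O)oc2cccc(C)c12)CO[Si](C)(C)C(C)(C)C
F12 | step 9 | 4-{[(2Z,6S)-3-({[tert-butyl(dimethyl)silyl]oxy}methyl)-6-hydroxy-6-[(2R)-2-methyloxiran-2-yl]hex-2-en-1-yl]oxy}-5-methyl-2H-chromen-2-one | C[C@@]3(CO3)[C@@H](O)CC/C(=C/COc1cc(=O)oc2cccc(C)c12)CO[Si](C)(C)C(C)(C)C
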